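I count here in percentage points of the share of E.X in E.X plus J, and a scale in points wants a zero.

    E + X ⇌ E.X (K1 = 0.55 M⁻¹, k1 = 3.3 M⁻¹ h⁻¹)
    G + X ⇌ G.X (K2 = 12 M⁻¹, k2 = 1.5 M⁻¹ h⁻¹)
    E ⇌ Z (K3 = 0.74, k3 = 0.98 h⁻¹)
    X → D (k4 = 0.059 h⁻¹)
    E.X ⇌ J (K5 = 1.3, k5 = 0.072 h⁻¹)

| setting | elm | ash | birch | larch | cedar |
|---|---|---|---|---|---|
| E | 0.13 M | 0.13 M (fed, over 8.0 h) | 0.13 M (fed, over 2.0 h) | 0.13 M | 0.13 M (in portions, 5, over 8.0 h) |
| X | 0.800 equiv | 0.800 equiv | 0.800 equiv | 0.800 equiv (fed, over 8.0 h) | 0.800 equiv |
| G | 5.00 equiv | 5.00 equiv | 5.00 equiv | 5.00 equiv | 5.00 equiv |
| time | 10 h | 10 h | 10 h | 10 h | 10 h |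
| remark | everything together at the start | all else is in the flask from the start; the feed brings no volume worth counting | all else is in the flask from the start; the feed brings no volume worth counting | all else is in the flask from the start; the feed brings no volume worth counting | first portion at the start, last at 8.0 h |

1. the flask that comes out highest in share of E.X in E.X plus J, or "all alike" when all lie within 1.5 percentage points (elm / ash / birch / larch / cedar / all alike)
2. share of E.X in E.X plus J at the end, elm
3. share of E.X in E.X plus J at the end, ash
4. share of E.X in E.X plus J at the end, birch
5. share of E.X in E.X plus J at the end, larch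
6. share of E.X in E.X plus J at the end, cedar

The exchange of E.X with J gives me that zero. For the exchange in isolation, [J]/[E.X] at rest equals 1.3, so E.X holds 43.5% of the pair. This isolated-exchange share, thermodynamic control of that one step taken apart from the loss X → D, is the zero of my scale and not a resting point of the flask.

But in elm the exchange relaxes with a half-life of 5.44 h, and the asked time of 10 h is about twice that, so the exchange is under way and not finished. J starts from nothing and is made from E.X, so I expect elm to stand above the zero, with the share still carrying the recipe.

The recipe acts through the time at which E.X is present. At the start of elm, binding constant times concentration is 7.8 for G and 0.071 for E, so G is the stronger holder of X. X that has had time with G therefore stands bound, while in elm E meets X still unbound. In ash E arrives slowly, over 8.0 h, to X that G already holds, and the later E.X has less time to pass into J. That is a direction for ash, and my hand gives no per cent beyond the zero.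

The forecast goes further: elm 50%, ash 68.5%, birch 58.5%, larch 59.5%, cedar 67%, with ash highest, on the ground that “J instead remembers the history”.

The simulation gives elm 50.8%, ash 70.1%, birch 58.7%, larch 60.7% and cedar 68.3%, so ash comes out highest. At 10.0 h E.X is 0.347% of the E charged in ash and 0.348% in elm, but J is 0.148% in ash and 0.337% in elm. Measured from the zero of 43.5%, ash stands 27 percentage points up and elm 7.3 points up. Elm read at 25 h gives 44.5%, which is 1.0 point up, and elm left until 100 h gives 40.2%, which is below the zero.

(All constants stand for no real mixture; the rest is arithmetic.)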